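**Retrosynthetic overview**

1. The route rests on ring A (C1–C6) of the 2,7'-cyclolignan: a pentasubstituted benzene with oxygen on C3, C4 and C5, whose C3 methoxy group presses against the guaiacyl ring C on C7'. Ring A is therefore made last, on a cyclohexene that already is ring B and carries C7', C8' and C8 in their final configuration.
2. Target ⇐ O-debenzylation, C4 silicon-to-oxygen exchange and C3 O-methylation ⇐ C3-hydroxy-C4-trimethylsilyl-C5-methoxy aryltetralin ⇐ benzannulation (bonds C1–C6, C5–C6, C3–C4, C2–C3) ⇐ cyclohexenyl diazomethyl ketone + (methoxyethynyl)trimethylsilane.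
3. Diazoketone ⇐ acetylcyclohexene (diazo transfer) ⇐ enol triflate (Stille coupling with an acetyl equivalent) ⇐ aryl cuprate addition and enolate triflation on (4R,5R)-cis-4,5-dimethylcyclohex-2-enone.
4. Enone ⇐ enantioselective lithium amide rearrangement of the meso epoxide of cis-4,5-dimethylcyclohexene ⇐ cis-1,2,3,6-tetrahydrophthalic anhydride.
5. Ring order: ring B comes with the anhydride, ring C is attached at C7' by the cuprate, ring A is closed last in the key step.

Key step: step 12

Assumption: the lithium amide of the (R)-proline-derived diamine is taken to select protons on the trans-epoxide of cis-4,5-dimethylcyclohexene in the same sense as its enantiomer does on cyclohexene oxide; if the sense proves opposite, the (S)-diamine is used with no other change.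

**Route**

Step 1
Reactants: 1 cis-1,2,3,6-tetrahydrophthalic anhydride (meso)
Product: 2 cis-cyclohex-4-ene-1,2-diyldimethanol (meso)
Conditions: LiAlH4, THF, 0 °C to reflux; then H2O, aq NaOH
Reagents that add atoms: none
Why: Exhaustive hydride reduction of the cyclic anhydride (LiAlH4 reduction) should give the diol without touching the cis ring junction, so the two future methyl carbons stay cis.

Step 2
Reactants: 2 cis-cyclohex-4-ene-1,2-diyldimethanol
Product: 3 cis-cyclohex-4-ene-1,2-diylbis(methylene) dimethanesulfonate (meso)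
Conditions: MsCl, Et3N, CH2Cl2, 0 °C
Reagents that add atoms: methanesulfonyl chloride, CS(=O)(=O)Cl
Why: Mesylation of both primary alcohols turns them into leaving groups and leaves the alkene and the two stereocentres alone.

Step 3
Reactants: 3 cis-cyclohex-4-ene-1,2-diylbis(methylene) dimethanesulfonate
Product: 4 cis-4,5-dimethylcyclohexene (meso)
Conditions: LiBHEt3, THF, 0 °C to rt; distillation
Reagents that add atoms: none
Why: SN2 displacement of the primary sulfonates by hydride (LiBHEt3 reduction, which attacks carbon and not sulfur) should give the volatile meso hydrocarbon.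

Step 4
Reactants: 4 cis-4,5-dimethylcyclohexene
Product: 5 (1R,3R,4S,6S)-3,4-dimethyl-7-oxabicyclo[4.1.0]heptane (meso trans-epoxide, oxygen anti to both methyl groups)
Conditions: mCPBA, CH2Cl2, 0 °C to rt; chromatographic removal of the minor syn-epoxide
Reagents that add atoms: meta-chloroperoxybenzoic acid, O=C(OO)c1cccc(Cl)c1
Why: Prilezhaev epoxidation should occur mainly on the face away from the pseudoaxial methyl group of the half-chair, and the minor syn-epoxide is removed because it would feed the enantiomeric series in step 5.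

Step 5
Reactants: 5 (1R,3R,4S,6S)-3,4-dimethyl-7-oxabicyclo[4.1.0]heptane
Product: 6 (1R,4R,5R)-4,5-dimethylcyclohex-2-en-1-ol (hydroxyl trans to both methyl groups)
Conditions: (R)-2-(pyrrolidin-1-ylmethyl)pyrrolidine, n-BuLi, THF, 0 °C to rt; H2O
Reagents that add atoms: none
Why: Enantioselective epoxide-to-allylic-alcohol rearrangement by a chiral lithium amide (syn β-elimination) should remove only the syn proton on C5, next to the (S)-configured oxirane carbon C6, so the carbinol carbon is (R) and the two methyl-bearing carbons, mirror images until now, become the (4R,5R) pair that ends as C8' and C8; the (R)-diamine is chosen because its enantiomer is known to convert cyclohexene oxide into (S)-cyclohex-2-enol.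

Step 6
Reactants: 6 (1R,4R,5R)-4,5-dimethylcyclohex-2-en-1-ol
Product: 7 (4R,5R)-4,5-dimethylcyclohex-2-en-1-one (cis-dimethyl)
Conditions: Dess–Martin periodinane, CH2Cl2, rt
Reagents that add atoms: none
Why: Dess–Martin oxidation of the secondary allylic alcohol under nearly neutral conditions should give the enone without epimerising the γ-carbon C4.

Step 7
Reactants: 8 4-bromo-2-methoxyphenol
Product: 9 1-(benzyloxy)-4-bromo-2-methoxybenzene
Conditions: BnBr, K2CO3, DMF, rt
Reagents that add atoms: benzyl bromide, BrCc1ccccc1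
Why: Williamson etherification protects the ring C phenol as a benzyl ether that tolerates the organolithium, cuprate, palladium and base steps and is removed at the end by hydrogenolysis.

Step 8
Reactants: 9 1-(benzyloxy)-4-bromo-2-methoxybenzene; 7 (4R,5R)-4,5-dimethylcyclohex-2-en-1-one
Product: 13 (3S,4R,5R)-3-[4-(benzyloxy)-3-methoxyphenyl]-4,5-dimethylcyclohex-1-en-1-yl trifluoromethanesulfonate, via aryllithium 10 (not isolated), via lithium diarylcuprate 11 (not isolated), via lithium enolate 12 (not isolated)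
Conditions: 9 (2.2 equiv), n-BuLi, THF, −78 °C; CuI (1.1 equiv), −78 to −30 °C; 7 (1.0 equiv), −78 °C; Comins' reagent, −78 °C to rt; aq NH4Cl
Reagents that add atoms: Comins' reagent, N-(5-chloropyridin-2-yl)-1,1,1-trifluoro-N-[(trifluoromethyl)sulfonyl]methanesulfonamide, FC(F)(F)S(=O)(=O)N(c1ccc(Cl)cn1)S(=O)(=O)C(F)(F)F
Why: Bromine–lithium exchange and transmetalation give Gilman cuprate 11, whose conjugate addition to 7 should occur by axial attack on the face opposite both methyl groups, setting C3 (the future C7') trans to the C4 methyl, and the regiodefined enolate 12 is trapped on oxygen as the enol triflate.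

Step 9
Reactants: 13 (3S,4R,5R)-3-[4-(benzyloxy)-3-methoxyphenyl]-4,5-dimethylcyclohex-1-en-1-yl trifluoromethanesulfonate
Product: 15 1-{(3S,4R,5R)-3-[4-(benzyloxy)-3-methoxyphenyl]-4,5-dimethylcyclohex-1-en-1-yl}ethan-1-one, via ethoxydiene 14 (not isolated)
Conditions: tributyl(1-ethoxyvinyl)stannane, Pd(PPh3)4 (5 mol %), LiCl, THF, reflux; then 1 M HCl, rt
Reagents that add atoms: tributyl(1-ethoxyvinyl)stannane, CCCC[Sn](CCCC)(CCCC)C(=C)OCC; water, O
Why: Stille coupling of the enol triflate with the 1-ethoxyvinyl stannane as acetyl anion equivalent gives enol ether 14, which mild aqueous acid hydrolyses to the methyl ketone without moving the ring double bond or cleaving the benzyl ether.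

Step 10
Reactants: 15 1-{(3S,4R,5R)-3-[4-(benzyloxy)-3-methoxyphenyl]-4,5-dimethylcyclohex-1-en-1-yl}ethan-1-one
Product: 17 2-diazo-1-{(3S,4R,5R)-3-[4-(benzyloxy)-3-methoxyphenyl]-4,5-dimethylcyclohex-1-en-1-yl}ethan-1-one, via trifluoroacetyl diketone 16 (not isolated)
Conditions: LiN(SiMe3)2, THF, −78 °C; CF3CO2CH2CF3, −78 °C; aq HCl wash, solvent switch; MsN3, Et3N, H2O, MeCN, rt
Reagents that add atoms: methanesulfonyl azide, CS(=O)(=O)N=[N+]=[N-]; 2,2,2-trifluoroethyl trifluoroacetate, O=C(OCC(F)(F)F)C(F)(F)F (its trifluoroacetyl group is carried only by 16)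
Why: Detrifluoroacetylative diazo transfer: kinetic deprotonation of the acetyl methyl group at −78 °C and Claisen acylation give diketone 16, which takes the diazo group from MsN3 with loss of the trifluoroacetyl group, avoiding the pyrazoline formation that enoyl chlorides suffer with diazomethane.

Step 11
Reactants: 18 chloroacetaldehyde dimethyl acetal
Product: 20 (methoxyethynyl)trimethylsilane, via lithium methoxyacetylide 19 (not isolated)
Conditions: LiNEt2 (3 equiv, from Et2NH and n-BuLi), THF, 0 °C; Me3SiCl, −78 °C to rt; distillation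
Reagents that add atoms: chlorotrimethylsilane, C[Si](C)(C)Cl
Why: Double β-elimination (methanol, then hydrogen chloride) and deprotonation by the lithium amide give acetylide 19, which Me3SiCl silylates on carbon (acetylide silylation).

Step 12
Reactants: 17 2-diazo-1-{(3S,4R,5R)-3-[4-(benzyloxy)-3-methoxyphenyl]-4,5-dimethylcyclohex-1-en-1-yl}ethan-1-one; 20 (methoxyethynyl)trimethylsilane
Product: 25 (7'R,8R,8'R)-4'-(benzyloxy)-3',5-dimethoxy-4-(trimethylsilyl)-2,7'-cyclolignan-3-ol, via vinylketene 21 (not isolated), via vinylcyclobutenone 22 (not isolated), via dienylketene 23 (not isolated), via cyclohexadienone 24 (not isolated)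
Conditions: 20 (3 equiv), hν (300 nm, Pyrex), ClCH2CH2Cl, rt; then 80 °C
Reagents that add atoms: none
Why: Light expels N2 from 17 and the cyclohexenyl group shifts from the carbonyl carbon to the diazo carbon (photochemical Wolff rearrangement, new bond C1–C6), giving vinylketene 21, whose carbonyl carbon (the future C3) is attacked by the silicon-bearing carbon of ynol ether 20 in a [2+2] cycloaddition (new bonds C3–C4 and C5–C6) to give 4-vinylcyclobutenone 22. At 80 °C the four-membered ring of 22 opens by 4π electrocyclic cleavage of its C3–C6 bond (reversibly, so the unproductive double-bond isomer is recycled) to dienylketene 23, and ring A is closed by thermal 6π electrocyclisation of 23, in which the ketene carbon C3 bonds to C2 of the former cyclohexene double bond; the cyclohexa-2,4-dienone 24 so formed tautomerises to phenol 25. The closest known reaction type is the Danheiser benzannulation in its diazoketone variant with alkoxyalkynes as ketenophiles. No lasting stereocentre is formed, since the sp3 carbons of 22 and 24 disappear on aromatisation, and C7', C8' and C8 take no part and meet no base. The step needs a single orientation of the ketene–alkyne union (silicon on C4, methoxy on C5), and the polarity of 20 secures it: the oxygen lone pair makes the silylated carbon the nucleophilic terminus, while the positive charge growing on the methoxy-bearing carbon is stabilised by oxygen and by the β-silicon. Excess 20 is used so that trapping of 21 outruns its dimerisation and the acylation of 25 by 21, and the 300 nm light spares the benzyl ether.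

Step 13
Reactants: 25 (7'R,8R,8'R)-4'-(benzyloxy)-3',5-dimethoxy-4-(trimethylsilyl)-2,7'-cyclolignan-3-ol
Product: 26 (7'R,8R,8'R)-4'-(benzyloxy)-3,3',5-trimethoxy-4-(trimethylsilyl)-2,7'-cyclolignan
Conditions: NaH, MeI, DMF, 0 °C to rt
Reagents that add atoms: iodomethane, CI
Why: Williamson O-methylation of the hindered C3 phenoxide with the small electrophile MeI should proceed despite the two ortho substituents, and the aprotic medium keeps the aryl–silicon bond intact.

Step 14
Reactants: 26 (7'R,8R,8'R)-4'-(benzyloxy)-3,3',5-trimethoxy-4-(trimethylsilyl)-2,7'-cyclolignan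
Product: 27 (7'R,8R,8'R)-4'-(benzyloxy)-4-iodo-3,3',5-trimethoxy-2,7'-cyclolignan
Conditions: ICl (1.05 equiv), CH2Cl2, −78 to 0 °C
Reagents that add atoms: iodine monochloride, ClI
Why: Electrophilic ipso-iododesilylation: ICl should attack C4, where the arenium ion is stabilised by the β-silicon and by both flanking methoxy groups, faster than any C–H position, and chloride then removes the silyl group.

Step 15
Reactants: 27 (7'R,8R,8'R)-4'-(benzyloxy)-4-iodo-3,3',5-trimethoxy-2,7'-cyclolignan
Product: 30 (7'R,8R,8'R)-4'-(benzyloxy)-3,3',5-trimethoxy-2,7'-cyclolignan-4-ol, via aryllithium 28 (not isolated), via lithium arylborate 29 (not isolated)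
Conditions: n-BuLi, THF, −78 °C; B(OMe)3, −78 °C to rt; H2O2, aq NaOH, 0 °C
Reagents that add atoms: hydrogen peroxide, OO; trimethyl borate, COB(OC)OC (its boron and methoxy groups are carried only by 29)
Why: Iodine–lithium exchange at −78 °C, faster than any deprotonation so the benzyl ether is safe, gives the 2,6-dimethoxyaryllithium 28, which B(OMe)3 traps as borate 29, and alkaline peroxide oxidation (aryl shift from boron to oxygen) gives the C4 phenol.

Step 16
Reactants: 30 (7'R,8R,8'R)-4'-(benzyloxy)-3,3',5-trimethoxy-2,7'-cyclolignan-4-ol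
Product: 31 (−)-(7'R,8R,8'R)-4,4'-dihydroxy-3,3',5-trimethoxy-2,7'-cyclolignan, that is (6R,7R,8R)-8-(4-hydroxy-3-methoxyphenyl)-1,3-dimethoxy-6,7-dimethyl-5,6,7,8-tetrahydronaphthalen-2-ol
Conditions: H2 (1 atm), 10% Pd/C, EtOAc–MeOH, rt
Reagents that add atoms: none
Why: Hydrogenolysis of the benzyl ether over palladium on carbon frees the ring C phenol and leaves the aryl methyl ethers and the three stereocentres untouched.

**Compound list**

1 | cis-1,2,3,6-tetrahydrophthalic anhydride (meso) | O=C1OC(=O)[C@@H]2CC=CC[C@H]12 | starting material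
2 | cis-cyclohex-4-ene-1,2-diyldimethanol (meso) | OC[C@@H]1CC=CC[C@@H]1CO | intermediate
3 | cis-cyclohex-4-ene-1,2-diylbis(methylene) dimethanesulfonate (meso) | CS(=O)(=O)OC[C@@H]1CC=CC[C@@H]1COS(C)(=O)=O | intermediate
4 | cis-4,5-dimethylcyclohexene (meso) | C[C@@H]1CC=CC[C@@H]1C | intermediate
5 | (1R,3R,4S,6S)-3,4-dimethyl-7-oxabicyclo[4.1.0]heptane (meso trans-epoxide, oxygen anti to both methyl groups) | C[C@@H]1C[C@H]2O[C@H]2C[C@@H]1C | intermediate
6 | (1R,4R,5R)-4,5-dimethylcyclohex-2-en-1-ol | C[C@@H]1C[C@@H](O)C=C[C@@H]1C | intermediate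
7 | (4R,5R)-4,5-dimethylcyclohex-2-en-1-one | C[C@@H]1CC(=O)C=C[C@@H]1C | intermediate
8 | 4-bromo-2-methoxyphenol | COc1cc(Br)ccc1O | starting material
9 | 1-(benzyloxy)-4-bromo-2-methoxybenzene | COc1cc(Br)ccc1OCc1ccccc1 | intermediate
10 | [4-(benzyloxy)-3-methoxyphenyl]lithium | COc1cc([Li])ccc1OCc1ccccc1 | intermediate
11 | lithium bis[4-(benzyloxy)-3-methoxyphenyl]cuprate | [Li+].COc1cc([Cu-]c2ccc(OCc3ccccc3)c(OC)c2)ccc1OCc1ccccc1 | intermediate
12 | lithium (3S,4R,5R)-3-[4-(benzyloxy)-3-methoxyphenyl]-4,5-dimethylcyclohex-1-en-1-olate | COc1cc([C@@H]2C=C(O[Li])C[C@@H](C)[C@H]2C)ccc1OCc1ccccc1 | intermediate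
13 | (3S,4R,5R)-3-[4-(benzyloxy)-3-methoxyphenyl]-4,5-dimethylcyclohex-1-en-1-yl trifluoromethanesulfonate | COc1cc([C@@H]2C=C(OS(=O)(=O)C(F)(F)F)C[C@@H](C)[C@H]2C)ccc1OCc1ccccc1 | intermediate
14 | (3S,4R,5R)-3-[4-(benzyloxy)-3-methoxyphenyl]-1-(1-ethoxyvinyl)-4,5-dimethylcyclohex-1-ene | COc1cc([C@@H]2C=C(C(=C)OCC)C[C@@H](C)[C@H]2C)ccc1OCc1ccccc1 | intermediate
15 | 1-{(3S,4R,5R)-3-[4-(benzyloxy)-3-methoxyphenyl]-4,5-dimethylcyclohex-1-en-1-yl}ethan-1-one | COc1cc([C@@H]2C=C(C(C)=O)C[C@@H](C)[C@H]2C)ccc1OCc1ccccc1 | intermediate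
16 | 1-{(3S,4R,5R)-3-[4-(benzyloxy)-3-methoxyphenyl]-4,5-dimethylcyclohex-1-en-1-yl}-4,4,4-trifluorobutane-1,3-dione | COc1cc([C@@H]2C=C(C(=O)CC(=O)C(F)(F)F)C[C@@H](C)[C@H]2C)ccc1OCc1ccccc1 | intermediate
17 | 2-diazo-1-{(3S,4R,5R)-3-[4-(benzyloxy)-3-methoxyphenyl]-4,5-dimethylcyclohex-1-en-1-yl}ethan-1-one | COc1cc([C@@H]2C=C(C(=O)C=[N+]=[N-])C[C@@H](C)[C@H]2C)ccc1OCc1ccccc1 | intermediate
18 | chloroacetaldehyde dimethyl acetal | COC(CCl)OC | starting material
19 | lithium methoxyacetylide | [Li]C#COC | intermediate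
20 | (methoxyethynyl)trimethylsilane | COC#C[Si](C)(C)C | intermediate
21 | 2-{(3S,4R,5R)-3-[4-(benzyloxy)-3-methoxyphenyl]-4,5-dimethylcyclohex-1-en-1-yl}ethen-1-one (vinylketene) | COc1cc([C@@H]2C=C(C=C=O)C[C@@H](C)[C@H]2C)ccc1OCc1ccccc1 | intermediate
22 | 4-{(3S,4R,5R)-3-[4-(benzyloxy)-3-methoxyphenyl]-4,5-dimethylcyclohex-1-en-1-yl}-3-methoxy-2-(trimethylsilyl)cyclobut-2-en-1-one (C4 of the four-membered ring undefined) | COc1cc([C@@H]2C=C(C3C(OC)=C([Si](C)(C)C)C3=O)C[C@@H](C)[C@H]2C)ccc1OCc1ccccc1 | intermediate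
23 | 4-{(3S,4R,5R)-3-[4-(benzyloxy)-3-methoxyphenyl]-4,5-dimethylcyclohex-1-en-1-yl}-3-methoxy-2-(trimethylsilyl)buta-1,3-dien-1-one, ketene carbon and cyclohexenyl group cis on the C3=C4 bond (dienylketene) | COc1cc([C@@H]2C=C(\C=C(OC)/C(=C=O)[Si](C)(C)C)C[C@@H](C)[C@H]2C)ccc1OCc1ccccc1 | intermediate
24 | keto tautomer of 25: ring A as cyclohexa-2,4-dienone with C3 ketone, sp3 C2–H (undefined), double bonds C4=C5 and C6=C1 | COc1cc([C@@H]2C3C(=O)C([Si](C)(C)C)=C(OC)C=C3C[C@@H](C)[C@H]2C)ccc1OCc1ccccc1 | intermediate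
25 | (7'R,8R,8'R)-4'-(benzyloxy)-3',5-dimethoxy-4-(trimethylsilyl)-2,7'-cyclolignan-3-ol, that is (6R,7R,8R)-8-[4-(benzyloxy)-3-methoxyphenyl]-3-methoxy-6,7-dimethyl-2-(trimethylsilyl)-5,6,7,8-tetrahydronaphthalen-1-ol | COc1cc([C@@H]2c3c(cc(OC)c([Si](C)(C)C)c3O)C[C@@H](C)[C@H]2C)ccc1OCc1ccccc1 | intermediate
26 | (7'R,8R,8'R)-4'-(benzyloxy)-3,3',5-trimethoxy-4-(trimethylsilyl)-2,7'-cyclolignan | COc1cc([C@@H]2c3c(cc(OC)c([Si](C)(C)C)c3OC)C[C@@H](C)[C@H]2C)ccc1OCc1ccccc1 | intermediate
27 | (7'R,8R,8'R)-4'-(benzyloxy)-4-iodo-3,3',5-trimethoxy-2,7'-cyclolignan | COc1cc([C@@H]2c3c(cc(OC)c(I)c3OC)C[C@@H](C)[C@H]2C)ccc1OCc1ccccc1 | intermediate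
28 | (7'R,8R,8'R)-4'-(benzyloxy)-4-lithio-3,3',5-trimethoxy-2,7'-cyclolignan | COc1cc([C@@H]2c3c(cc(OC)c([Li])c3OC)C[C@@H](C)[C@H]2C)ccc1OCc1ccccc1 | intermediate
29 | lithium trimethoxy[(7'R,8R,8'R)-4'-(benzyloxy)-3,3',5-trimethoxy-2,7'-cyclolignan-4-yl]borate | [Li+].COc1cc([C@@H]2c3c(cc(OC)c([B-](OC)(OC)OC)c3OC)C[C@@H](C)[C@H]2C)ccc1OCc1ccccc1 | intermediate
30 | (7'R,8R,8'R)-4'-(benzyloxy)-3,3',5-trimethoxy-2,7'-cyclolignan-4-ol | COc1cc([C@@H]2c3c(cc(OC)c(O)c3OC)C[C@@H](C)[C@H]2C)ccc1OCc1ccccc1 | intermediate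
31 | (−)-(7'R,8R,8'R)-4,4'-dihydroxy-3,3',5-trimethoxy-2,7'-cyclolignan | COc1cc([C@@H]2c3c(cc(OC)c(O)c3OC)C[C@@H](C)[C@H]2C)ccc1O | target

**Step count**

Total steps: 16. Longest linear sequence: 14 steps (steps 1–6, 8–10, 12–16).

**Steps most likely to fail**

Step 12. The [2+2] addition of vinylketene 21 to the silicon-capped ynol ether may be too slow, because the SiMe3 group sits on the attacking carbon; the ketene would then be lost to dimerisation or to acylation of phenol already formed. The fallback sets out from 17 and 18 and comes back at 30.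
- 18 is converted with NaNH2 in liquid NH3, then water, into the unhindered ketenophile methoxyacetylene F1.
- The same photochemical benzannulation of 17 with it should run through 4-{(3S,4R,5R)-3-[4-(benzyloxy)-3-methoxyphenyl]-4,5-dimethylcyclohex-1-en-1-yl}-3-methoxycyclobut-2-en-1-one F2, the derived silicon-free dienylketene F3 and the silicon-free cyclohexa-2,4-dienone F4.
- This should give (7'R,8R,8'R)-4'-(benzyloxy)-3',5-dimethoxy-2,7'-cyclolignan-3-ol F5, in which C4 carries hydrogen.
- O-Methylation (NaH, MeI, DMF) gives (7'R,8R,8'R)-4'-(benzyloxy)-3,3',5-trimethoxy-2,7'-cyclolignan F6.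
- Directed ortho-lithiation of this ether between the C3 and C5 methoxy groups (n-BuLi, TMEDA, THF, 0 °C) gives aryllithium 28, and borylation and oxidation as in step 15 lead through 29 to 30.

Step 14. The iodine electrophile may attack the free C6–H position of ring A or a position of ring C instead of the silylated C4 (loss of ipso selectivity), or the silyl group may be lost by protodesilylation through traces of acid. The fallback sets out from 26 and comes back at 31.
- 26 is treated with excess BCl3 and pentamethylbenzene as benzyl cation scavenger (CH2Cl2, −78 to 0 °C); BCl3 does not substitute aromatic C–H positions under these conditions.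
- Ipso-borodesilylation at C4 and cleavage of the benzyl ether in the same flask should give (7'R,8R,8'R)-4-(dichloroboryl)-4'-(dichloroboryloxy)-3,3',5-trimethoxy-2,7'-cyclolignan F7.
- Aqueous quench gives (7'R,8R,8'R)-4'-hydroxy-3,3',5-trimethoxy-2,7'-cyclolignan-4-ylboronic acid F8.
- Oxidation with H2O2 and aq NaOH at 0 °C gives the target 31, so steps 15 and 16 are not needed.

Step 5. The chiral lithium amide may discriminate the two enantiotopic syn protons poorly, or in the opposite sense, so that 6 is formed with low enantiomeric purity. The fallback sets out from 5 and comes back at 6.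
- 5 is rearranged without chiral control (LiNEt2, Et2O, reflux) to the racemate, that is 6 together with its enantiomer (1S,4S,5S)-4,5-dimethylcyclohex-2-en-1-ol F9.
- Esterification with (S)-2-methoxy-2-phenylacetic acid (DCC, DMAP, CH2Cl2) gives (1R,4R,5R)-4,5-dimethylcyclohex-2-en-1-yl (2S)-2-methoxy-2-phenylacetate F10 and (1S,4S,5S)-4,5-dimethylcyclohex-2-en-1-yl (2S)-2-methoxy-2-phenylacetate F11.
- The two diastereomers are separated by chromatography or crystallisation, and saponification of the (1R,4R,5R) ester (LiOH, THF–H2O) gives 6.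

**Further compounds**

F1 | step 12 | methoxyacetylene | COC#C
F2 | step 12 | 4-{(3S,4R,5R)-3-[4-(benzyloxy)-3-methoxyphenyl]-4,5-dimethylcyclohex-1-en-1-yl}-3-methoxycyclobut-2-en-1-one | COc1cc([C@@H]2C=C(C3C(OC)=CC3=O)C[C@@H](C)[C@H]2C)ccc1OCc1ccccc1
F3 | step 12 | silicon-free dienylketene, 4-{(3S,4R,5R)-3-[4-(benzyloxy)-3-methoxyphenyl]-4,5-dimethylcyclohex-1-en-1-yl}-3-methoxybuta-1,3-dien-1-one | COc1cc([C@@H]2C=C(\C=C(OC)/C=C=O)C[C@@H](C)[C@H]2C)ccc1OCc1ccccc1
F4 | step 12 | silicon-free cyclohexa-2,4-dienone (keto tautomer of F5) | COc1cc([C@@H]2C3C(=O)C=C(OC)C=C3C[C@@H](C)[C@H]2C)ccc1OCc1ccccc1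
F5 | step 12 | (7'R,8R,8'R)-4'-(benzyloxy)-3',5-dimethoxy-2,7'-cyclolignan-3-ol | COc1cc([C@@H]2c3c(cc(OC)cc3O)C[C@@H](C)[C@H]2C)ccc1OCc1ccccc1
F6 | step 12 | (7'R,8R,8'R)-4'-(benzyloxy)-3,3',5-trimethoxy-2,7'-cyclolignan | COc1cc([C@@H]2c3c(cc(OC)cc3OC)C[C@@H](C)[C@H]2C)ccc1OCc1ccccc1
F7 | step 14 | (7'R,8R,8'R)-4-(dichloroboryl)-4'-(dichloroboryloxy)-3,3',5-trimethoxy-2,7'-cyclolignan | COc1cc([C@@H]2c3c(cc(OC)c(B(Cl)Cl)c3OC)C[C@@H](C)[C@H]2C)ccc1OB(Cl)Cl
F8 | step 14 | (7'R,8R,8'R)-4'-hydroxy-3,3',5-trimethoxy-2,7'-cyclolignan-4-ylboronic acid | COc1cc([C@@H]2c3c(cc(OC)c(B(O)O)c3OC)C[C@@H](C)[C@H]2C)ccc1O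
F9 | step 5 | (1S,4S,5S)-4,5-dimethylcyclohex-2-en-1-ol | C[C@H]1C[C@H](O)C=C[C@H]1C
F10 | step 5 | (1R,4R,5R)-4,5-dimethylcyclohex-2-en-1-yl (2S)-2-methoxy-2-phenylacetate | C[C@@H]1C[C@@H](OC(=O)[C@@H](OC)c2ccccc2)C=C[C@@H]1C
F11 | step 5 | (1S,4S,5S)-4,5-dimethylcyclohex-2-en-1-yl (2S)-2-methoxy-2-phenylacetate | C[C@H]1C[C@H](OC(=O)[C@@H](OC)c2ccccc2)C=C[C@H]1C
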